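We begin with the last readings. The earlier flasks and the two asked about each hold 1.5 mM of free catalyst:

| setting | spring | dusk | summer | theta | beta |
|---|---|---|---|---|---|
| substrate | 0.57 M | 2 M | 1.5 M | 1.5 M | 0.40 M |
| free catalyst | 1.5 mM | 1.5 mM | 1.5 mM | 1.5 mM | 1.5 mM |
| added ligand | 8.7 mM | 8.7 mM | 5.5 mM | 8.7 mM | 6.0 mM |
| remark | run made earlier | run made earlier | run made earlier |  |  |
| time |  |  |  | 25 h | 15 h |

| run | time / h | target / % |
|---|---|---|
| spring | 3.00 | 4.4 |
| spring | 6.00 | 7.6 |
| spring | 8.00 | 10.7 |
| spring | 12.0 | 14.3 |
| spring | 15.0 | 20.4 |
| spring | 20.0 | 22.8 |
| dusk | 3.00 | 3.8 |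
| dusk | 6.00 | 2.8 |
| dusk | 8.00 | 4.2 |
| dusk | 12.0 | 6.6 |
| dusk | 15.0 | 11.1 |
| dusk | 20.0 | 12.0 |
| summer | 1.33 | 1.1 |
| summer | 2.50 | 2.0 |
| summer | 5.00 | 4.3 |
| summer | 10.0 | 8.0 |
| summer | 20.0 | 15.2 |

(standard deviation of a reading: 1 percentage point)

- the winner by amount of target, in percent of the substrate charged; "neither" if no more than 2 percentage points parts them (theta / beta / neither)
- how much target is there at the end, in percent of the substrate charged: theta
- how much target is there at the end, in percent of the substrate charged: beta



We read the final row of each run against its charge. Dividing the time by the fraction of substrate turned into target gives a turnover time, the hours that pace needs for the whole charge. Spring gives 87.7 h and dusk 167 h, at the same added ligand.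

A first-order rate gives equal turnover times at any charge, and a zero-order rate gives times in proportion to the charge. Dusk's c substrate is 3.51 times spring's, but its turnover time is 1.90 times spring's, so the order lies between the two.

We therefore draw a straight line of turnover time against c substrate. Its slope gives a rate ceiling of 18.1 mM h⁻¹ for this catalyst charge. Its intercept gives 1.02 M for K, the bend level: the c substrate at which the rate stands at 0.5 of its ceiling (the Michaelis constant). The order in substrate is then K/(K + c substrate), and the fraction made is ceiling times time over K + c substrate.

Summer, with less added ligand, has a turnover time of 132 h, which on the same ceiling gives K = 0.883 M. That gap is no larger than the scatter of one reading can make, but summer's ligand lies nearest beta's, so we use this K for beta.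

Theta then runs at order 0.404 and we expect 18.0%. Beta runs at order 0.688 and we expect 21.2%. So we expect beta to lead by 3.2 percentage points, which is more than the margin.

The forecast, from a fit of its own, gave 17.5% for theta and 22.5% for beta, so beta: “Absolute rate therefore saturates in substrate.”

The flask gives 17.6% for theta and 21.7% for beta, so the winner is beta.

    substrate + free catalyst → catalyst intermediate (k = 37.0 L mol⁻¹ h⁻¹)
    catalyst intermediate → free catalyst + target (k = 12.0 h⁻¹)
    free catalyst + added ligand ⇌ idle complex, settled at all times (K = 98.0 L mol⁻¹)
    free catalyst + target → free catalyst + over-reaction product (k = 14.0 L mol⁻¹ h⁻¹)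
    target + free catalyst ⇌ isomer of the product + free catalyst, rate k5*[free catalyst]*[target] forward; the back reaction follows from the equilibrium constant (K = 8.70, k = 38.0 L mol⁻¹ h⁻¹)

Beta shows 21.7% of target mainly because we read it at 15 h and not at 150 h: left that long, beta holds 7.06%. Our bend level belongs to this early stretch of the run. For theta read at 15 h, the bend level 1.02 M keeps the order at 0.404 and puts the fraction made at 10.8%, and that flask gives 11.5%.

All runs were generated by integration for substances that don't exist; scatter was added.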